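**Numbering.** Compounds 1–27 are numbered in the order of the steps. Locants C1–C8 are those of the bicyclo[4.2.0]octene core of 27 (C1 and C6 ring fusion, C2 and C5 oxygen-bearing, C7 pyranone-bearing, C8 the CH–CH3 carbon). C9 is the pyranone carbon bonded to C7. These locants are used for every intermediate.

## Analysis of the target

Target 27 is a cis-fused bicyclo[4.2.0]oct-3-ene whose six-membered ring is bridged from C2 to C5 by a peroxide, so the core is a cyclobutane-fused 2,3-dioxabicyclo[2.2.2]oct-5-ene. C7 carries a 2-methoxy-3,5-dimethyl-4-pyranone bonded through C9. There are six stereocentres: C1, C6, C7 and C8 on the cyclobutane, and the peroxide bridgeheads C2 and C5. On the cyclobutane, the methyl groups of C1, C7 and C8 and the hydrogen of C6 lie on one face. The six-membered ring and the pyranone lie on the other face, so three carbon substituents are mutually cis on C1, C6 and C7, and C1 and C7 are quaternary. The peroxide sits on the face of the six-membered ring that carries the C1 methyl group and the C6 hydrogen, anti to C7 and C8. The O–O bond does not survive reducing agents, low-valent metals or strong base (C2–H invites Kornblum–DeLaMare cleavage). The methoxypyranone is sensitive to hot acid, strong nucleophiles and ultraviolet light, and the diene that precedes the peroxide can open electrocyclically on heating. The hard parts are the crowded cyclobutane with two quaternary centres in a 1,3-relationship and a mild, late entry to the peroxide. The strategy rests on the C3=C4 alkene flanked by the oxygenated C2 and C5: read as C2(=O)–C3(CH3)=C4H–C5(O), it is the enone of a γ-oxygenated cyclohexenone. An ethyl ketone on C1 and an aldehyde on the C5 carbinol carbon form this enone by aldol condensation.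

## Retrosynthetic reasoning

**27 ⇒ 26.** The C2–O and C5–O bonds are cut together. This is the only cut that removes the peroxide and both bridgehead stereocentres while keeping C3=C4 as the central bond of a diene. All reductive and basic chemistry can then precede the O–O bond. The forward photo-oxygenation has to add to the diene face anti to C7 and C8.

**26 ⇒ 25 ⇒ 24 ⇒ 23.** The diene is traced to an ene-diol by putting oxygen back on C2 and C5, then to the silyl ether 24 and the enone 23. No C–C bond is cut, and the oxygen pattern reached is exactly what an aldol condensation gives. Forward, a 1,2-reduction, a desilylation and a reductive 1,4-elimination are needed; the configurations of C2 and C5 in 24 and 25 do not matter.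

**23 ⇒ 21.** The C3=C4 bond is cut, opening the six-membered ring to a C1 ethyl ketone and an aldehyde on C5. It is cut here because C1 and C5 are quaternary: only C3 can be the nucleophile and only C4 the electrophile, so the ring closure has a single outcome. The forward reaction must enolise, add and dehydrate without disturbing the pyranone or the silyl ether.

**21 ⇒ 20 ⇒ 19 ⇒ 18 ⇒ 17 ⇒ 14 + 15.** The pyranone is opened at its lactone C–O bond and at the bond from C9 to its ring neighbour. This leads back to the C9 aldehyde 14 and the β-keto ester 15. The C4 aldehyde stays masked as a dimethyl acetal so that only C9 reacts, and is released just before the key step. The heterocycle is therefore finished before the enone, diene and peroxide appear.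

**14 ⇒ 12.** C4 and C9 are recognised as the two ends of one cyclopentene double bond. That ring (C5, C4, C9 fused to the cyclobutane at C6–C7) is what holds the C6 and C7 carbon substituents cis. Forward, an ozonolysis must give the two termini in different form.

**12 ⇒ 11 ⇒ 10 ⇒ 8 (through 9).** The ethyl ketone goes back to the hindered acid and its methyl ester. The C8–CH3 and C1–CH3 bonds are then cut, leading to the cyclobutene ester 8. Forward, conjugate methylation and enolate methylation both occur on the convex face of a bicyclo[3.2.0] skeleton, placing the C1, C7 and C8 methyl groups on one face and the acyl carbon at C1 cis to C5.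

**8 ⇒ 7 ⇒ 6 ⇒ 5.** The C5–CH3 bond is cut back to a ring ketone, and the C4=C9 alkene back to a β-silyloxy ketone. The silyloxy stereocentre at C9 is a control element that is expelled once it has done its work.

**5 ⇒ 3 + 4, then 3 ⇒ 2 ⇒ 1.** The cyclobutene bonds C6–C1 and C7–C8 are cut, giving a cyclic enone and an alkyne. The cyclic enone fixes C6 and C7 by cis fusion, and the neighbouring silyloxy group fixes the face, hence the absolute configuration. The enone 3 comes from commercial 1 by conjugate methylation and re-oxidation.

**Why no open-chain alkene partner.** A shorter intermolecular photocycloaddition of an open-chain trisubstituted alkene was not adopted. It passes through a freely rotating 1,4-diradical, so the alkene geometry is not transmitted to C7 and C8. It also has no built-in preference for the required regiochemistry or for placing the large C7 substituent on the crowded face.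

## Alternatives that were turned down

**Alternative 1:** The disconnection is the cyclobutane bond C6–C7, made by a [3,3] shift. In A2, C9 is tied through oxygen to the doubly allylic C4 of a cyclohexa-2,5-diene. Forward, the silyl ketene acetal of A2 would undergo an Ireland–Claisen rearrangement: C6–C7 forms as C4–O breaks, the eight-membered lactone contracts to the four-membered ring, and acid A1 emerges with the C2–C5 diene in place.
- For: one pericyclic step gives the ring, the diene and an acid handle at C7; the C4 configuration is relayed to C6 and C7 through a cyclic transition state; no deoxygenation is needed afterwards. On step count after the key step it is stronger than the chosen route.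
- Against: A2 is a 1,4-bridged cyclohexadiene whose own synthesis must already set C1, C8 and the C4–O bond on one face. The enolate geometry of a medium-ring lactone cannot be chosen and the shift must pass through a boat inside the bicycle, so the C7 configuration follows from constraints that cannot be tuned. The pyranone would then have to be built from the neopentyl acid of A1 beside a thermally and oxidatively labile diene.
- In its place, the chosen strategy is longer after its key step but installs the pyranone before the diene exists and derives every cyclobutane centre from cis ring fusion or convex-face attack.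

**Alternative 2:** The disconnection is one C–O bond of the peroxide, C2–O, with the O–O bond kept. Forward, the tertiary hydroperoxide at C5 of cyclohexenone A4 (carbonyl at C4, alkene C2=C3) would add in conjugate fashion to C2 and close the 2,5-epidioxy bridge, giving the saturated keto peroxide A3.
- For: it avoids both the labile diene and the low-valent titanium step, the bridge can only form cis, and the cyclohexenone could come from a similar aldol closure. On mildness of the peroxide-forming step it is at least as good as photo-oxygenation.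
- Against: in A3, C4 is still a ketone and C3 is sp3. The C3=C4 bond of 27 would have to be introduced after the peroxide is present, by enolisation and deoxygenation. Those conditions (strong base, hydride or palladium) cause Kornblum–DeLaMare cleavage or O–O reduction in an endoperoxide with hydrogen on C2. The β-peroxy ketone of A3 can also revert by E1cB, and the hydroperoxide of A4 must be installed with facial control next to the pyranone.
- In its place, the chosen strategy ends with the peroxide-forming step, which creates C3=C4 at the same time, so nothing is done to the molecule once the O–O bond exists.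

**Alternative 3:** The disconnection is C7–C8, traced back to a five-membered ketone. A6 is a cis-hydrindanone with the diazo group on C7. Forward, irradiation of A6 in methanol would trigger a Wolff rearrangement: C8 migrates with retention, the cyclopentanone contracts and ester A5 forms.
- For: the four-membered ring comes from a six–five bicycle that ordinary annulation chemistry can supply; the migrating carbon is unambiguous; C8 is epimerisable beforehand and could be set under thermodynamic control. The C4 carbonyl of A5 sits where the diene must end, so the diene would be two steps away against four from 23; on that count it is stronger.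
- Against: A5 has only hydrogen and the ester on C7, so the quaternary centre must be completed by alkylation and the whole pyranone built from a neopentyl ester at the end, beside the enone or diene. The enone chromophore of A6 competes for the light, and C1, C6 and C8 must be set in a separate synthesis of the hydrindanone.
- In its place, the chosen strategy carries the pyranone through the ring-forming events instead of appending it last, and its aldol closure needs no control of regiochemistry.

Key step: step 16

Remark on the chemistry: 1, 4 and 15 are taken as commercially available; stereocentres that are removed later are left undefined where they form as mixtures (the peroxy-acetal carbon of 13, the three chain centres of 17, C3 and C4 of 22) or drawn as the expected epimer (C2 of 24 and 25), and none of them bears on 27.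

## Route

Step 1
Reactants: 1 (S)-4-(tert-butyldimethylsilyloxy)cyclopent-2-en-1-one
Product: 2 (3S,4S)-4-(tert-butyldimethylsilyloxy)-3-methyl-1-(trimethylsilyloxy)cyclopent-1-ene
Conditions: Me2CuLi (from MeLi, CuI), Me3SiCl, THF, −78 °C; Et3N, cold aq NaHCO3 work-up
Reagents that add atoms: lithium dimethylcuprate, [Li+].C[Cu-]C; chlorotrimethylsilane, C[Si](C)(C)Cl
Why: Conjugate addition of a Gilman cuprate with silyl trapping of the regiodefined enolate; methyl enters trans to the silyloxy group, and trapping at low temperature keeps the enolate from equilibrating to the isomer that would expel the silyloxy group. The methyl-bearing stereocentre is removed again in step 2.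

Step 2
Reactants: 2 (3S,4S)-4-(tert-butyldimethylsilyloxy)-3-methyl-1-(trimethylsilyloxy)cyclopent-1-ene
Product: 3 (S)-4-(tert-butyldimethylsilyloxy)-3-methylcyclopent-2-en-1-one
Conditions: Pd(OAc)2 (1 equiv), MeCN, rt
Reagents that add atoms: none
Why: Saegusa–Ito oxidation: the palladium enolate formed from the silyl enol ether has its only β-hydrogen on the methyl-bearing carbon, so β-hydride elimination returns the enone with the methyl group on its β-carbon (the future C7) and leaves the silyloxy stereocentre untouched.

Step 3
Reactants: 3 (S)-4-(tert-butyldimethylsilyloxy)-3-methylcyclopent-2-en-1-one; 4 methyl prop-2-ynoate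
Product: 5 methyl (4S)-4-(tert-butyldimethylsilyloxy)-5-methyl-2-oxobicyclo[3.2.0]hept-6-ene-7-carboxylate
Conditions: hν (365 nm), 4 (10 equiv), CH2Cl2, −40 °C, stopped at partial conversion
Reagents that add atoms: none
Why: Enone–alkyne [2+2] photocycloaddition of a cyclic enone triplet: cis fusion puts C6–H and C7–CH3 on one cyclobutene face and C5 and C9 on the other, and the alkyne should add anti to the C9 silyloxy group, which sets the absolute configuration of C6 and C7. The ester-bearing alkyne carbon is expected to bond to the enone α-carbon C6 (acceptor-substituted partner, and the congested β-carbon C7 takes the unsubstituted terminus), giving C6–C1 and C7–C8.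

Step 4
Reactants: 5 methyl (4S)-4-(tert-butyldimethylsilyloxy)-5-methyl-2-oxobicyclo[3.2.0]hept-6-ene-7-carboxylate
Product: 6 methyl 5-methyl-2-oxobicyclo[3.2.0]hepta-3,6-diene-7-carboxylate
Conditions: DBU (cat.), CH2Cl2, 0 °C → rt
Reagents that add atoms: none
Why: E1cB elimination of a β-silyloxy ketone through the C4 enolate; the C9 stereocentre is erased after use and the C4=C9 alkene that is cleaved in step 10 is installed. C6–H is not enolised because that would place three sp2 carbons in the four-membered ring.

Step 5
Reactants: 6 methyl 5-methyl-2-oxobicyclo[3.2.0]hepta-3,6-diene-7-carboxylate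
Product: 7 methyl 2-hydroxy-2,5-dimethylbicyclo[3.2.0]hepta-3,6-diene-7-carboxylate
Conditions: MeLi, CeCl3, THF, −78 °C; aq work-up
Reagents that add atoms: methyllithium, [Li]C
Why: 1,2-Addition of the weakly basic organocerium reagent MeCeCl2 to the enone carbonyl, in preference to the ester and to conjugate addition. Attack on the convex face, anti to the cyclobutene, should put the new methyl exo and the C5 oxygen endo; this centre disappears in step 19.

Step 6
Reactants: 7 methyl 2-hydroxy-2,5-dimethylbicyclo[3.2.0]hepta-3,6-diene-7-carboxylate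
Product: 8 methyl 2-(tert-butyldimethylsilyloxy)-2,5-dimethylbicyclo[3.2.0]hepta-3,6-diene-7-carboxylate
Conditions: TBSOTf, 2,6-lutidine, CH2Cl2, −78 → 0 °C
Reagents that add atoms: tert-butyldimethylsilyl triflate, CC(C)(C)[Si](C)(C)OS(=O)(=O)C(F)(F)F
Why: Silylation with the silyl triflate and a hindered pyridine base is the standard protection of a hindered tertiary alcohol and is non-acidic, so the tertiary allylic C–O bond is not ionised.

Step 7
Reactants: 8 methyl 2-(tert-butyldimethylsilyloxy)-2,5-dimethylbicyclo[3.2.0]hepta-3,6-diene-7-carboxylate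
Product: 10 methyl 2-(tert-butyldimethylsilyloxy)-2,5,6,7-tetramethylbicyclo[3.2.0]hept-3-ene-7-carboxylate, via lithium ester enolate 9 (not isolated)
Conditions: Me2CuLi (from MeLi, CuI), Et2O, −78 → −30 °C; then MeI, HMPA, −30 °C → rt
Reagents that add atoms: lithium dimethylcuprate, [Li+].C[Cu-]C; iodomethane, CI
Why: Tandem conjugate addition–enolate alkylation: the strained cyclobutene ester should accept methyl at C8 on the convex face of the bicyclo[3.2.0] skeleton. Enolate 9 should then be methylated at C1 on the same face, because the concave face is blocked by the fully substituted C5. This puts the C1, C7 and C8 methyl groups cis and the ester cis to C5 and C9.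

Step 8
Reactants: 10 methyl 2-(tert-butyldimethylsilyloxy)-2,5,6,7-tetramethylbicyclo[3.2.0]hept-3-ene-7-carboxylate
Product: 11 2-(tert-butyldimethylsilyloxy)-2,5,6,7-tetramethylbicyclo[3.2.0]hept-3-ene-7-carboxylic acid
Conditions: NaSEt, DMF, 100 °C; then aq HCl
Reagents that add atoms: none
Why: SN2 dealkylation of the methyl ester by thiolate at the methyl carbon, which avoids attack at the neopentyl carbonyl carbon and leaves the tertiary silyl ether and the alkene alone.

Step 9
Reactants: 11 2-(tert-butyldimethylsilyloxy)-2,5,6,7-tetramethylbicyclo[3.2.0]hept-3-ene-7-carboxylic acid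
Product: 12 1-[2-(tert-butyldimethylsilyloxy)-2,5,6,7-tetramethylbicyclo[3.2.0]hept-3-en-7-yl]propan-1-one
Conditions: EtLi (3 equiv), Et2O, 0 °C → rt; then H2O
Reagents that add atoms: ethyllithium, [Li]CC
Why: Ketone synthesis from a carboxylic acid and an alkyllithium: the lithium carboxylate adds one equivalent to give a geminal dilithium alkoxide that collapses to the ketone only on work-up, so the hindered acid gives the ethyl ketone without over-addition.

Step 10
Reactants: 12 1-[2-(tert-butyldimethylsilyloxy)-2,5,6,7-tetramethylbicyclo[3.2.0]hept-3-en-7-yl]propan-1-one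
Product: 14 2-[2-(tert-butyldimethylsilyloxy)-1,1-dimethoxypropan-2-yl]-1,3,4-trimethyl-3-propanoylcyclobutane-1-carbaldehyde, via methoxy hydroperoxide acetal 13 (not isolated)
Conditions: O3, CH2Cl2/MeOH, −78 °C; TsOH·H2O (cat.), −78 °C → rt; NaHCO3; Me2S, rt
Reagents that add atoms: ozone, [O-][O+]=O; methanol, CO
Why: Ozonolysis with differentiation of the two termini: Criegee fragmentation of the primary ozonide should place the carbonyl oxide on C9, remote from the electron-withdrawing C5–O bond, where methanol traps it. The C4 aldehyde is acetalised under acid before the C9 methoxy hydroperoxide is reduced to the aldehyde. The cis relation of the C6 and C7 substituents, fixed by the former ring, is kept.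

Step 11
Reactants: 14 2-[2-(tert-butyldimethylsilyloxy)-1,1-dimethoxypropan-2-yl]-1,3,4-trimethyl-3-propanoylcyclobutane-1-carbaldehyde; 15 methyl 2-methyl-3-oxopentanoate
Product: 17 methyl 5-[2-[2-(tert-butyldimethylsilyloxy)-1,1-dimethoxypropan-2-yl]-1,3,4-trimethyl-3-propanoylcyclobutyl]-5-hydroxy-2,4-dimethyl-3-oxopentanoate, via ketoester dianion 16 (not isolated)
Conditions: 15, NaH then n-BuLi, THF, 0 °C; 14, −78 °C; AcOH
Reagents that add atoms: none
Why: Aldol addition of a β-keto ester dianion through its more nucleophilic γ-carbon to the only aldehyde present; at −78 °C the hindered ethyl ketone and the acetal should not compete. The three new stereocentres are removed in steps 12 and 13.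

Step 12
Reactants: 17 methyl 5-[2-[2-(tert-butyldimethylsilyloxy)-1,1-dimethoxypropan-2-yl]-1,3,4-trimethyl-3-propanoylcyclobutyl]-5-hydroxy-2,4-dimethyl-3-oxopentanoate
Product: 18 methyl 5-[2-[2-(tert-butyldimethylsilyloxy)-1,1-dimethoxypropan-2-yl]-1,3,4-trimethyl-3-propanoylcyclobutyl]-2,4-dimethyl-3,5-dioxopentanoate
Conditions: Dess–Martin periodinane, CH2Cl2, 0 °C → rt
Reagents that add atoms: none
Why: Dess–Martin oxidation of the secondary alcohol under nearly neutral conditions gives the 3,5-diketo ester without retro-aldol cleavage and without touching the acetal or silyl ether.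

Step 13
Reactants: 18 methyl 5-[2-[2-(tert-butyldimethylsilyloxy)-1,1-dimethoxypropan-2-yl]-1,3,4-trimethyl-3-propanoylcyclobutyl]-2,4-dimethyl-3,5-dioxopentanoate
Product: 19 6-[2-[2-(tert-butyldimethylsilyloxy)-1,1-dimethoxypropan-2-yl]-1,3,4-trimethyl-3-propanoylcyclobutyl]-4-hydroxy-3,5-dimethyl-2H-pyran-2-one
Conditions: DBU, toluene, 60 °C; then AcOH
Reagents that add atoms: none
Why: Base-mediated lactonisation: the enol oxygen of the C9 ketone attacks the ester carbonyl (6-exo-trig acyl substitution) and methanol is lost, the usual closure of a 3,5-diketo ester to a 4-hydroxy-2-pyranone.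

Step 14
Reactants: 19 6-[2-[2-(tert-butyldimethylsilyloxy)-1,1-dimethoxypropan-2-yl]-1,3,4-trimethyl-3-propanoylcyclobutyl]-4-hydroxy-3,5-dimethyl-2H-pyran-2-one
Product: 20 6-[2-[2-(tert-butyldimethylsilyloxy)-1,1-dimethoxypropan-2-yl]-1,3,4-trimethyl-3-propanoylcyclobutyl]-2-methoxy-3,5-dimethyl-4H-pyran-4-one
Conditions: MeOTf, CH2Cl2, 0 °C → rt; aq NaHCO3 work-up
Reagents that add atoms: methyl triflate, COS(=O)(=O)C(F)(F)F
Why: O-Methylation of the neutral vinylogous acid with a hard methylating agent takes place at the lactone carbonyl oxygen; loss of the proton from the 4-hydroxy group then gives the 2-methoxy-4-pyranone, not the 4-methoxy-2-pyranone that alkylation of the anion would give.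

Step 15
Reactants: 20 6-[2-[2-(tert-butyldimethylsilyloxy)-1,1-dimethoxypropan-2-yl]-1,3,4-trimethyl-3-propanoylcyclobutyl]-2-methoxy-3,5-dimethyl-4H-pyran-4-one
Product: 21 2-(tert-butyldimethylsilyloxy)-2-[2-(6-methoxy-3,5-dimethyl-4-oxo-4H-pyran-2-yl)-2,3,4-trimethyl-4-propanoylcyclobutyl]propanal
Conditions: CF3CO2H/H2O, CHCl3, 0 °C
Reagents that add atoms: water, O
Why: Acid hydrolysis of a dimethyl acetal; the tertiary silyl ether and the methoxypyranone should tolerate brief exposure to cold aqueous acid, and the aldehyde has no α-hydrogen to lose.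

Step 16
Reactants: 21 2-(tert-butyldimethylsilyloxy)-2-[2-(6-methoxy-3,5-dimethyl-4-oxo-4H-pyran-2-yl)-2,3,4-trimethyl-4-propanoylcyclobutyl]propanal
Product: 23 5-(tert-butyldimethylsilyloxy)-7-(6-methoxy-3,5-dimethyl-4-oxo-4H-pyran-2-yl)-1,3,5,7,8-pentamethylbicyclo[4.2.0]oct-3-en-2-one, via aldol adduct 22 (not isolated)
Conditions: NaOMe (0.3 equiv), MeOH, 0 → 40 °C
Reagents that add atoms: none
Why: Methoxide reversibly forms the only enolate available, at the C3 methylene of the ethyl ketone, and this adds to the non-enolisable C4 aldehyde to give β-hydroxy ketone 22; E1cB loss of water through the C3 enolate then gives the conjugated enone 23 irreversibly. The closest known reaction type is the intramolecular aldol condensation that closes the cyclohexenone in a Robinson annulation. The six-membered ring closes in the 6-(enolendo)-exo-trig mode, helped by the two reacting chains being held cis on C1 and C6 of the cyclobutane. No lasting stereocentre is created: C3 and C4 of 22 become sp2, and C1, C5, C6, C7 and C8 carry no acidic hydrogen and cannot epimerise. The step needs regioselectivity (which carbonyl is nucleophile and which electrophile) and chemoselectivity against the pyranone; the first is secured by the quaternary C1 and C5, the second by the vinylogous-ester character of the pyranone carbonyl and the non-acidic pyranone methyl groups. Dehydration can go in one direction only, since C5 bears no hydrogen. The protic medium keeps the aldolate protonated, which should suppress migration of the silyl group from the C5 to the C4 oxygen.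

Step 17
Reactants: 23 5-(tert-butyldimethylsilyloxy)-7-(6-methoxy-3,5-dimethyl-4-oxo-4H-pyran-2-yl)-1,3,5,7,8-pentamethylbicyclo[4.2.0]oct-3-en-2-one
Product: 24 6-[5-(tert-butyldimethylsilyloxy)-2-hydroxy-1,3,5,7,8-pentamethylbicyclo[4.2.0]oct-3-en-7-yl]-2-methoxy-3,5-dimethyl-4H-pyran-4-one
Conditions: NaBH4, CeCl3·7H2O, MeOH, −20 °C
Reagents that add atoms: none
Why: Luche 1,2-reduction of the enone to the allylic alcohol; the pyranone carbonyl, a doubly donor-stabilised vinylogous ester, should not be reduced. Hydride is expected on the face anti to the cyclobutane, but the C2 configuration is immaterial because C2 becomes sp2 in step 19.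

Step 18
Reactants: 24 6-[5-(tert-butyldimethylsilyloxy)-2-hydroxy-1,3,5,7,8-pentamethylbicyclo[4.2.0]oct-3-en-7-yl]-2-methoxy-3,5-dimethyl-4H-pyran-4-one
Product: 25 6-(2,5-dihydroxy-1,3,5,7,8-pentamethylbicyclo[4.2.0]oct-3-en-7-yl)-2-methoxy-3,5-dimethyl-4H-pyran-4-one
Conditions: Bu4NF, THF, rt → 45 °C
Reagents that add atoms: none
Why: Fluoride-induced cleavage of the tertiary silyl ether; the basic, non-acidic conditions avoid ionising the tertiary allylic C5–O bond.

Step 19
Reactants: 25 6-(2,5-dihydroxy-1,3,5,7,8-pentamethylbicyclo[4.2.0]oct-3-en-7-yl)-2-methoxy-3,5-dimethyl-4H-pyran-4-one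
Product: 26 2-methoxy-3,5-dimethyl-6-(1,3,5,7,8-pentamethylbicyclo[4.2.0]octa-2,4-dien-7-yl)-4H-pyran-4-one
Conditions: TiCl3, LiAlH4, THF, 0 °C → rt
Reagents that add atoms: none
Why: Reductive 1,4-elimination of a 2-ene-1,4-diol by low-valent titanium: both C–O bonds of the titanium bis-alkoxide are cleaved with shift of the double bond, giving the 1,3-diene whatever the relative configuration of C2 and C5. The cyclobutane stereocentres are not involved.

Step 20
Reactants: 26 2-methoxy-3,5-dimethyl-6-(1,3,5,7,8-pentamethylbicyclo[4.2.0]octa-2,4-dien-7-yl)-4H-pyran-4-one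
Product: 27 2-methoxy-3,5-dimethyl-6-(1,3,5,7,8-pentamethyl-2,5-epidioxybicyclo[4.2.0]oct-3-en-7-yl)-4H-pyran-4-one
Conditions: O2, methylene blue (cat.), visible light, CH2Cl2, 0 °C
Reagents that add atoms: dioxygen, O=O
Why: [4+2] Cycloaddition of singlet oxygen to the cisoid ring diene; attack should occur on the convex face, anti to C7, C8 and the endo pyranone and syn to the C1 methyl group and C6–H. This sets C2 and C5 together and leaves C3=C4 between them.

## Compound list

1 | (S)-4-(tert-butyldimethylsilyloxy)cyclopent-2-en-1-one | O=C1C=C[C@@H](O[Si](C)(C)C(C)(C)C)C1 | starting material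
2 | (3S,4S)-4-(tert-butyldimethylsilyloxy)-3-methyl-1-(trimethylsilyloxy)cyclopent-1-ene (methyl trans to the silyloxy group) | C[C@H]1C=C(O[Si](C)(C)C)C[C@@H]1O[Si](C)(C)C(C)(C)C | intermediate
3 | (S)-4-(tert-butyldimethylsilyloxy)-3-methylcyclopent-2-en-1-one | CC1=CC(=O)C[C@@H]1O[Si](C)(C)C(C)(C)C | intermediate
4 | methyl prop-2-ynoate (methyl propiolate) | C#CC(=O)OC | starting material
5 | methyl (4S)-4-(tert-butyldimethylsilyloxy)-5-methyl-2-oxobicyclo[3.2.0]hept-6-ene-7-carboxylate; cis ring fusion (C6–H and C7–CH3 on one face), cyclobutene on the face opposite the silyloxy group | COC(=O)C1=C[C@]2(C)[C@@H](O[Si](C)(C)C(C)(C)C)CC(=O)[C@H]12 | intermediate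
6 | methyl 5-methyl-2-oxobicyclo[3.2.0]hepta-3,6-diene-7-carboxylate; ring-fusion centres as in 5 | COC(=O)C1=C[C@]2(C)C=CC(=O)[C@H]12 | intermediate
7 | methyl 2-hydroxy-2,5-dimethylbicyclo[3.2.0]hepta-3,6-diene-7-carboxylate; C5 methyl on the convex face, hydroxyl on the concave face (syn to the cyclobutene), ring fusion as in 5 | COC(=O)C1=C[C@]2(C)C=C[C@](C)(O)[C@H]12 | intermediate
8 | methyl 2-(tert-butyldimethylsilyloxy)-2,5-dimethylbicyclo[3.2.0]hepta-3,6-diene-7-carboxylate; configuration as 7 | COC(=O)C1=C[C@]2(C)C=C[C@](C)(O[Si](C)(C)C(C)(C)C)[C@H]12 | intermediate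
9 | lithium enolate of methyl 2-(tert-butyldimethylsilyloxy)-2,5,6-trimethylbicyclo[3.2.0]hept-3-ene-7-carboxylate; C8 methyl on the convex face, cis to the C7 methyl | COC(O[Li])=C1[C@@H](C)[C@]2(C)C=C[C@](C)(O[Si](C)(C)C(C)(C)C)[C@H]12 | intermediate
10 | methyl 2-(tert-butyldimethylsilyloxy)-2,5,6,7-tetramethylbicyclo[3.2.0]hept-3-ene-7-carboxylate; methyl groups at positions 5, 6 and 7 (C7, C8 and C1) cis on the convex face, ester on the concave face, C5 as in 7 | COC(=O)[C@]1(C)[C@@H](C)[C@]2(C)C=C[C@](C)(O[Si](C)(C)C(C)(C)C)[C@H]12 | intermediate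
11 | 2-(tert-butyldimethylsilyloxy)-2,5,6,7-tetramethylbicyclo[3.2.0]hept-3-ene-7-carboxylic acid; configuration as 10 | OC(=O)[C@]1(C)[C@@H](C)[C@]2(C)C=C[C@](C)(O[Si](C)(C)C(C)(C)C)[C@H]12 | intermediate
12 | 1-[2-(tert-butyldimethylsilyloxy)-2,5,6,7-tetramethylbicyclo[3.2.0]hept-3-en-7-yl]propan-1-one; configuration as 10 | CCC(=O)[C@]1(C)[C@@H](C)[C@]2(C)C=C[C@](C)(O[Si](C)(C)C(C)(C)C)[C@H]12 | intermediate
13 | 1-[2-[2-(tert-butyldimethylsilyloxy)-1,1-dimethoxypropan-2-yl]-3-[hydroperoxy(methoxy)methyl]-1,3,4-trimethylcyclobutyl]propan-1-one; ring configuration as 14, peroxy-acetal carbon as a mixture | COC(OO)[C@@]1(C)[C@H](C)[C@@](C)(C(=O)CC)[C@H]1[C@@](C)(O[Si](C)(C)C(C)(C)C)C(OC)OC | intermediate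
14 | 2-[2-(tert-butyldimethylsilyloxy)-1,1-dimethoxypropan-2-yl]-1,3,4-trimethyl-3-propanoylcyclobutane-1-carbaldehyde; formyl (on C7), side chain (on C6) and propanoyl (on C1) mutually cis, the three ring methyl groups on the other face, C5 as in 7 | O=C[C@@]1(C)[C@H](C)[C@@](C)(C(=O)CC)[C@H]1[C@@](C)(O[Si](C)(C)C(C)(C)C)C(OC)OC | intermediate
15 | methyl 2-methyl-3-oxopentanoate | CCC(=O)C(C)C(=O)OC | starting material
16 | sodium lithium dianion of methyl 2-methyl-3-oxopentanoate (carbanions at C2 and C4) | [Na+].[Li+].C[CH-]C(=O)[C-](C)C(=O)OC | intermediate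
17 | methyl 5-[2-[2-(tert-butyldimethylsilyloxy)-1,1-dimethoxypropan-2-yl]-1,3,4-trimethyl-3-propanoylcyclobutyl]-5-hydroxy-2,4-dimethyl-3-oxopentanoate; ring and C5 as in 14, chain centres as mixtures | COC(=O)C(C)C(=O)C(C)C(O)[C@@]1(C)[C@H](C)[C@@](C)(C(=O)CC)[C@H]1[C@@](C)(O[Si](C)(C)C(C)(C)C)C(OC)OC | intermediate
18 | methyl 5-[2-[2-(tert-butyldimethylsilyloxy)-1,1-dimethoxypropan-2-yl]-1,3,4-trimethyl-3-propanoylcyclobutyl]-2,4-dimethyl-3,5-dioxopentanoate; ring and C5 as in 14 | COC(=O)C(C)C(=O)C(C)C(=O)[C@@]1(C)[C@H](C)[C@@](C)(C(=O)CC)[C@H]1[C@@](C)(O[Si](C)(C)C(C)(C)C)C(OC)OC | intermediate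
19 | 6-[2-[2-(tert-butyldimethylsilyloxy)-1,1-dimethoxypropan-2-yl]-1,3,4-trimethyl-3-propanoylcyclobutyl]-4-hydroxy-3,5-dimethyl-2H-pyran-2-one; ring and C5 as in 14 | CC1=C(O)C(C)=C([C@@]2(C)[C@H](C)[C@@](C)(C(=O)CC)[C@H]2[C@@](C)(O[Si](C)(C)C(C)(C)C)C(OC)OC)OC1=O | intermediate
20 | 6-[2-[2-(tert-butyldimethylsilyloxy)-1,1-dimethoxypropan-2-yl]-1,3,4-trimethyl-3-propanoylcyclobutyl]-2-methoxy-3,5-dimethyl-4H-pyran-4-one; ring and C5 as in 14 | COc1oc([C@@]2(C)[C@H](C)[C@@](C)(C(=O)CC)[C@H]2[C@@](C)(O[Si](C)(C)C(C)(C)C)C(OC)OC)c(C)c(=O)c1C | intermediate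
21 | 2-(tert-butyldimethylsilyloxy)-2-[2-(6-methoxy-3,5-dimethyl-4-oxo-4H-pyran-2-yl)-2,3,4-trimethyl-4-propanoylcyclobutyl]propanal; pyranone (C7), silyloxy aldehyde chain (C6) and propanoyl (C1) cis, the C1, C7 and C8 methyl groups on the other face | COc1oc([C@@]2(C)[C@H](C)[C@@](C)(C(=O)CC)[C@H]2[C@@](C)(O[Si](C)(C)C(C)(C)C)C=O)c(C)c(=O)c1C | intermediate
22 | 5-(tert-butyldimethylsilyloxy)-4-hydroxy-7-(6-methoxy-3,5-dimethyl-4-oxo-4H-pyran-2-yl)-1,3,5,7,8-pentamethylbicyclo[4.2.0]octan-2-one; C3 and C4 as mixtures, other centres as 23 | COc1oc([C@@]2(C)[C@H](C)[C@@]3(C)C(=O)C(C)C(O)[C@](C)(O[Si](C)(C)C(C)(C)C)[C@@H]23)c(C)c(=O)c1C | intermediate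
23 | 5-(tert-butyldimethylsilyloxy)-7-(6-methoxy-3,5-dimethyl-4-oxo-4H-pyran-2-yl)-1,3,5,7,8-pentamethylbicyclo[4.2.0]oct-3-en-2-one; cis ring fusion, C1, C7 and C8 methyl groups and C6–H on one cyclobutane face, pyranone cis to C5, silyloxy group on the ring face anti to C7 and C8 | COc1oc([C@@]2(C)[C@H](C)[C@@]3(C)C(=O)C(C)=C[C@](C)(O[Si](C)(C)C(C)(C)C)[C@@H]23)c(C)c(=O)c1C | intermediate
24 | 6-[5-(tert-butyldimethylsilyloxy)-2-hydroxy-1,3,5,7,8-pentamethylbicyclo[4.2.0]oct-3-en-7-yl]-2-methoxy-3,5-dimethyl-4H-pyran-4-one; C2 hydroxyl drawn trans to the C5 silyloxy group, other centres as 23 | COc1oc([C@@]2(C)[C@H](C)[C@@]3(C)[C@@H](O)C(C)=C[C@](C)(O[Si](C)(C)C(C)(C)C)[C@@H]23)c(C)c(=O)c1C | intermediate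
25 | 6-(2,5-dihydroxy-1,3,5,7,8-pentamethylbicyclo[4.2.0]oct-3-en-7-yl)-2-methoxy-3,5-dimethyl-4H-pyran-4-one; configuration as 24 | COc1oc([C@@]2(C)[C@H](C)[C@@]3(C)[C@@H](O)C(C)=C[C@](C)(O)[C@@H]23)c(C)c(=O)c1C | intermediate
26 | 2-methoxy-3,5-dimethyl-6-(1,3,5,7,8-pentamethylbicyclo[4.2.0]octa-2,4-dien-7-yl)-4H-pyran-4-one; cis ring fusion, C1, C7 and C8 methyl groups and C6–H on one cyclobutane face | COc1oc([C@@]2(C)[C@H](C)[C@@]3(C)C=C(C)C=C(C)[C@@H]23)c(C)c(=O)c1C | intermediate
27 | 2-methoxy-3,5-dimethyl-6-(1,3,5,7,8-pentamethyl-2,5-epidioxybicyclo[4.2.0]oct-3-en-7-yl)-4H-pyran-4-one (CNP0183511.1); peroxide bridge anti to C7 and C8 | COc1oc([C@@]2(C)[C@H](C)[C@@]3(C)[C@@H]4OO[C@@](C)(C=C4C)[C@@H]23)c(C)c(=O)c1C | target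

## Step count and least certain steps

Total step count: 20. Longest linear sequence: 20 steps (1 → 27); 4 and 15 each enter in a single step.

**Step 16 (key step).** The most likely failure is migration of the silyl group from the C5 oxygen to the C4 aldolate oxygen, followed by loss of silanolate. That would give the enone as the free C5 alcohol, which is still usable because step 18 produces that alcohol anyway. More damaging would be base-induced degradation of the methoxypyranone before dehydration is complete, because dehydration needs the hindered C3 position to be enolised a second time. Fallback: setting out from acetal 20, the ethyl ketone is converted with LiN(iPr)2 and Me3SiCl into its trimethylsilyl enol ether F1. A catalytic amount of Me3SiOTf in CH2Cl2 at −78 °C then ionises the dimethyl acetal, and the enol ether closes the same C3–C4 bond in a Mukaiyama-type aldol reaction to give the β-methoxy ketone F2. DBU removes methanol and the route is rejoined at enone 23.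

**Step 3.** Two things may go wrong: bond formation between the enone and the unsymmetrical alkyne with poor regioselectivity, and a secondary 1,3-acyl shift of the β,γ-unsaturated ketone product on continued irradiation. Fallback: setting out from enone 3, irradiation with methyl (E)-3-methoxyacrylate gives the saturated methoxy cyclobutane ester F3. Here the donor and acceptor ends of the alkene both direct the ester-bearing carbon to C6, and the product cannot undergo an acyl shift. DBU converts F3 into the cyclopentenone F4, MeLi/CeCl3 gives the tertiary alcohol F5, and TBSOTf gives the silyl ether F6. LiN(iPr)2 at −78 °C then expels methoxide from the ester enolate and gives cyclobutene ester 8.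

**Step 10.** The primary ozonide may fragment in the unwanted direction, with the carbonyl oxide on C4, which would exchange the free and the masked aldehyde. Fallback: setting out from alkene 12, ozonolysis in CH2Cl2 with plain Me2S work-up gives the dialdehyde F7. The α-silyloxy aldehyde at C4, the more electrophilic of the two, is then converted selectively into its dimethyl acetal with HC(OMe)3 and a catalytic amount of CeCl3·7H2O in MeOH, which rejoins the route at 14.

**Step 19.** Low-valent titanium or residual hydride may reduce the pyranone carbonyl, and the diene may open electrocyclically if the mixture has to be heated. Fallback: setting out from enone 23, samarium diiodide (SmI2) in THF/MeOH cleaves the γ-silyloxy group reductively, and protonation of the dienolate at C3 gives the β,γ-unsaturated ketone F8. KN(SiMe3)2 and PhNTf2 give the dienyl triflate F9. Reduction with Pd(OAc)2, PPh3, Bu3N and HCO2H then delivers diene 26, bypassing steps 17 to 19.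

## Further compounds

F1 | step 16 | trimethylsilyl enol ether of the ethyl ketone of 20 (ring configuration and C5 as in 20) | COc1oc([C@@]2(C)[C@H](C)[C@@](C)(C(O[Si](C)(C)C)=CC)[C@H]2[C@@](C)(O[Si](C)(C)C(C)(C)C)C(OC)OC)c(C)c(=O)c1C
F2 | step 16 | 5-(tert-butyldimethylsilyloxy)-4-methoxy-7-(6-methoxy-3,5-dimethyl-4-oxo-4H-pyran-2-yl)-1,3,5,7,8-pentamethylbicyclo[4.2.0]octan-2-one (C3 and C4 as mixtures, other centres as 23) | COc1oc([C@@]2(C)[C@H](C)[C@@]3(C)C(=O)C(C)C(OC)[C@](C)(O[Si](C)(C)C(C)(C)C)[C@@H]23)c(C)c(=O)c1C
F3 | step 3 | methyl (4S)-4-(tert-butyldimethylsilyloxy)-6-methoxy-5-methyl-2-oxobicyclo[3.2.0]heptane-7-carboxylate (ring fusion as 5, the methoxy- and ester-bearing carbons as mixtures) | COC(=O)C1C(OC)[C@]2(C)[C@@H](O[Si](C)(C)C(C)(C)C)CC(=O)[C@H]12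
F4 | step 3 | methyl 6-methoxy-5-methyl-2-oxobicyclo[3.2.0]hept-3-ene-7-carboxylate (ring fusion as 5) | COC(=O)C1C(OC)[C@]2(C)C=CC(=O)[C@H]12
F5 | step 3 | methyl 2-hydroxy-6-methoxy-2,5-dimethylbicyclo[3.2.0]hept-3-ene-7-carboxylate (C5 as in 7) | COC(=O)C1C(OC)[C@]2(C)C=C[C@](C)(O)[C@H]12
F6 | step 3 | methyl 2-(tert-butyldimethylsilyloxy)-6-methoxy-2,5-dimethylbicyclo[3.2.0]hept-3-ene-7-carboxylate (C5 as in 7) | COC(=O)C1C(OC)[C@]2(C)C=C[C@](C)(O[Si](C)(C)C(C)(C)C)[C@H]12
F7 | step 10 | 2-[2-(tert-butyldimethylsilyloxy)-1-oxopropan-2-yl]-1,3,4-trimethyl-3-propanoylcyclobutane-1-carbaldehyde (configuration as 14) | O=C[C@@]1(C)[C@H](C)[C@@](C)(C(=O)CC)[C@H]1[C@@](C)(O[Si](C)(C)C(C)(C)C)C=O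
F8 | step 19 | 7-(6-methoxy-3,5-dimethyl-4-oxo-4H-pyran-2-yl)-1,3,5,7,8-pentamethylbicyclo[4.2.0]oct-4-en-2-one (C3 as a mixture, cyclobutane centres as 23) | COc1oc([C@@]2(C)[C@H](C)[C@@]3(C)C(=O)C(C)C=C(C)[C@@H]23)c(C)c(=O)c1C
F9 | step 19 | 7-(6-methoxy-3,5-dimethyl-4-oxo-4H-pyran-2-yl)-1,3,5,7,8-pentamethylbicyclo[4.2.0]octa-2,4-dien-2-yl trifluoromethanesulfonate (cyclobutane centres as 26) | COc1oc([C@@]2(C)[C@H](C)[C@@]3(C)C(OS(=O)(=O)C(F)(F)F)=C(C)C=C(C)[C@@H]23)c(C)c(=O)c1C
A1 | alternative 1 | 1,3,5,7,8-pentamethylbicyclo[4.2.0]octa-2,4-diene-7-carboxylic acid | O=C(O)[C@@]1(C)[C@H](C)[C@@]2(C)C=C(C)C=C(C)[C@@H]12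
A2 | alternative 1 | bridged dienyl lactone, 1,5,6,8,9-pentamethyl-3-oxabicyclo[4.2.2]deca-7,9-dien-4-one (C7 of the target numbering as either epimer) | O=C1O[C@@H]2C(C)=C[C@@](C)(C=C2C)[C@@H](C)C1C
A3 | alternative 2 | 2,5-epidioxy-7-(6-methoxy-3,5-dimethyl-4-oxo-4H-pyran-2-yl)-1,3,5,7,8-pentamethylbicyclo[4.2.0]octan-4-one | COc1oc([C@@]2(C)[C@H](C)[C@@]3(C)[C@@H]4OO[C@@](C)(C(=O)[C@H]4C)[C@@H]23)c(C)c(=O)c1C
A4 | alternative 2 | 5-hydroperoxy-7-(6-methoxy-3,5-dimethyl-4-oxo-4H-pyran-2-yl)-1,3,5,7,8-pentamethylbicyclo[4.2.0]oct-2-en-4-one | COc1oc([C@@]2(C)[C@H](C)[C@@]3(C)C=C(C)C(=O)[C@](C)(OO)[C@@H]23)c(C)c(=O)c1C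
A5 | alternative 3 | methyl 1,3,5,8-tetramethyl-4-oxobicyclo[4.2.0]oct-2-ene-7-carboxylate | COC(=O)[C@H]1[C@H](C)[C@@]2(C)C=C(C)C(=O)[C@H](C)[C@@H]12
A6 | alternative 3 | α-diazo ketone of the cis-hydrindanone, 1-diazo-3,3a,5,7-tetramethyl-3,3a,7,7a-tetrahydro-1H-indene-2,6-dione | [N-]=[N+]=C1C(=O)[C@H](C)[C@@]2(C)C=C(C)C(=O)[C@H](C)[C@@H]12
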